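(The earlier runs and the new flask were generated by integration for substances that don't exist, noise included.)

Do not read two close end readings as a capture agent without effect: larch at 4.1 mM and maple at 17 mM end at 15.8 % and 16.0 % open intermediate, a gap of 0.2 percentage points against a scatter of 0.5 points, and a small slope can hide in that.

| flask | substrate | reagent | capture agent | remark | time |
|---|---|---|---|---|---|
| larch | 0.086 M | 0.0516 M | 4.1 mM | run made earlier |  |
| maple | 0.086 M | 0.0516 M | 17 mM | run made earlier |  |
| oak | 0.086 M | 0.0516 M | 58 mM | run made earlier |  |
| dawn | 0.086 M | 0.0516 M | 4.00 mM |  | 5.0 min |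
| summer | 0.086 M | 0.0516 M | 8.00 mM |  | 5.0 min |
| autumn | 0.086 M | 0.0516 M | 15.0 mM |  | 5.0 min |
| dusk | 0.086 M | 0.0516 M | 30.0 mM |  | 5.0 min |
| noon | 0.086 M | 0.0516 M | 60.0 mM |  | 5.0 min |

- larch (time / min: open intermediate / %, target / %): 0.417: 11.7, 0.6; 1.33: 20.8, 4.1; 2.50: 20.6, 10.3; 4.00: 17.5, 15.6; 5.00: 15.8, 19.9
- maple (time / min: open intermediate / %, target / %): 0.417: 12.0, 0.7; 1.33: 19.7, 3.9; 2.50: 20.1, 10.5; 4.00: 17.8, 16.1; 5.00: 16.0, 19.9
- oak (time / min: open intermediate / %, target / %): 1.00: 18.2, 2.4; 2.00: 19.1, 7.6; 3.00: 17.5, 11.8; 4.00: 17.1, 15.2; 5.00: 14.1, 18.0

(readings scatter by 0.5 percentage points)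

- "hardly changes" means that all values lie within two and a half points (for a concentration: within two and a half percent of the largest)

* amount of open intermediate at the end, in percent of the substrate charged for dawn, summer, autumn, dusk, noon, in this order
* the shape of the row from first to last (rises all the way / hardly changes / falls, then rises / rises, then falls / falls all the way)

Solve the row at both ends and join them straight. Take larch and oak and read the capture slope 0.315 /M, the drop in end open intermediate, as a fraction of the substrate charged, per unit of added [capture agent]. It rests on two readings, so it carries their scatter. From 4.00 mM to 60.0 mM it gives a span of 1.8 points against the margin of 2.5 points, so expect a row that hardly changes, running from near 15.8 % down to about 14.0 %.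

The forecast gives 15.9 %, 15.9 %, 15.7 %, 15.2 %, 14.5 %, shape hardly changes, and takes the lower oak readings to suggest “a real but small effect”; its last point stands higher than mine.

The flasks give 16.2 %, 16.1 %, 15.9 %, 15.4 %, 14.5 %, shape hardly changes.

    substrate + reagent ⇌ open intermediate (K = 14.1 /M, k = 0.139 /M/s)
    open intermediate ⇌ target + by-product (K = 0.0619 M, k = 0.00408 /s)
    open intermediate + capture agent → trapped intermediate (k = 0.0152 /M/s)

In dawn, with each step taken net, open intermediate was made 3.81 times faster than it was used up at 0.682 min, but by 5.00 min making ran at 0.582 of using up, and open intermediate had fallen from 19.9 % at 2.50 min to 16.2 %. Capture ran beside this as a slow pseudo-first-order leak: the half-life of open intermediate by capture alone, in dawn at the end, is 3.4 h, long against 5.0 min, and noon ends with 4.36 % trapped intermediate and 94 % of its capture agent left. From dawn to noon the row drops 1.7 points, beside the 1.8 points reckoned from the capture slope. For dusk, the capture slope taken from dawn gives 15.4 %, and dusk holds 15.4 %.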